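**Target.** 2-Hydroxy-5-methoxy-3-{[(1R,2R,4aR,8aS)-1,2,4a-trimethyl-5-methylidenedecahydronaphthalen-1-yl]methyl}cyclohexa-2,5-diene-1,4-dione.

Assumption: the SMILES is taken as drawn, i.e. (5R,8R,9R,10S) in avarane numbering. Reading the SMILES, 5‑CH3, 10‑H, 9‑CH2Ar and 8‑CH3 are on one face and 9‑CH3 on the other (cis-decalin).

Numbering used in the "Why" lines: C4 = carbon bearing the exocyclic CH2; C5 = ring-fusion C–CH3; C8 = CH(CH3); C9 = quaternary C(CH3)(CH2Ar); C10 = ring-fusion CH; C1–C3 = the CH2 chain from C10 to C4. Ar = 2,3,5,6-tetramethoxyphenyl.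

## Retrosynthetic overview

1. Quinone ⇐ tetramethoxyarene 13 (CAN oxidation, then selective vinylogous-ester hydrolysis); C4=CH2 ⇐ Wittig on decalone 12.
2. Ring A (C1–C10 bond, then C5–CH3) ⇐ chloro enone 11 by a cathodic 6-endo cyclisation with angular methylation of the enolate.
3. 11 ⇐ vinyl triflate 9 (carbonylative Negishi); 9 ⇐ enone 8 by Me2CuLi addition anti to the C8 methyl (sets C9) and enolate triflation.
4. 8 ⇐ (R)-4-methylcyclohex-2-enone 4 + tetramethoxybenzyl Grignard; 4 ⇐ (R)-pulegone 1, which supplies C8, the only purchased stereocentre.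
5. Ring order: ring B is the pulegone ring; the arene is attached as a benzyl group; ring A is closed last; the quinone is unmasked at the end.

## Route

**Step 1**
Reactants: 1, (R)-(+)-pulegone
Product: 2, (R)-3-methyl-6-(propan-2-ylidene)cyclohex-1-en-1-yl trifluoromethanesulfonate
Conditions: LDA, THF, −78 °C; PhNTf2, −78 → 0 °C
Reagents that add atoms: N-phenylbis(trifluoromethanesulfonimide), O=S(=O)(N(c1ccccc1)S(=O)(=O)C(F)(F)F)C(F)(F)F
Why: Kinetic LDA deprotonation of the enone at the α′-CH2 and O-triflation of the cross-conjugated enolate give the dienyl triflate (a known reaction of pulegone); the C8 stereocentre is remote and untouched.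

**Step 2**
Reactants: 2
Product: 3, (R)-3-methyl-6-oxocyclohex-1-en-1-yl trifluoromethanesulfonate (4-methyl-2-triflyloxycyclohex-2-enone)
Conditions: O3, CH2Cl2/MeOH, −78 °C; Me2S
Reagents that add atoms: ozone, [O-][O+]=O
Why: Chemoselective ozonolysis: the electron-rich tetrasubstituted isopropylidene alkene is cleaved much faster than the electron-poor triflyloxy alkene, revealing the C5 ketone and expelling acetone.

**Step 3**
Reactants: 3
Product: 4, (R)-4-methylcyclohex-2-en-1-one
Conditions: Pd(OAc)2, PPh3, HCO2H, n-Bu3N, DMF, 60 °C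
Reagents that add atoms: none
Why: Pd(0)/formate hydrogenolysis of the enol triflate (Cacchi reduction) gives the known enone without touching the γ-stereocentre.

**Step 4**
Reactants: 5, 1,2,4,5-tetramethoxybenzene
Product: 6, (2,3,5,6-tetramethoxyphenyl)methanol
Conditions: n-BuLi, TMEDA, THF, 0 °C; (CH2O)n, 0 °C → rt
Reagents that add atoms: formaldehyde (paraformaldehyde), C=O
Why: Directed ortho-lithiation at the CH flanked by two methoxy groups, then hydroxymethylation.

**Step 5**
Reactants: 6
Product: 7, 3-(chloromethyl)-1,2,4,5-tetramethoxybenzene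
Conditions: SOCl2, CH2Cl2, 0 °C (used crude)
Reagents that add atoms: thionyl chloride, O=S(Cl)Cl
Why: Standard chlorination of an electron-rich benzylic alcohol.

**Step 6**
Reactants: 4; 7
Product: 8, (R)-4-methyl-3-[(2,3,5,6-tetramethoxyphenyl)methyl]cyclohex-2-en-1-one
Conditions: 7, Mg, THF, 0 °C; CuBr·SMe2 (10 mol %), 4, −78 °C; then PhS(Cl)=N-t-Bu, −78 °C → rt
Reagents that add atoms: none (all new heavy atoms come from 7)
Why: Cu-catalysed 1,4-addition of the benzylic Grignard gives the regiodefined magnesium enolate, which the sulfinimidoyl chloride dehydrogenates in the same pot (Mukaiyama–Matsuo α-sulfenylation and syn-elimination across C9–C10) to the β-benzyl enone; the transient C9 centre is erased and C8 is untouched.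

**Step 7**
Reactants: 8
Product: 9, (3R,4R)-3,4-dimethyl-3-[(2,3,5,6-tetramethoxyphenyl)methyl]cyclohex-1-en-1-yl trifluoromethanesulfonate
Conditions: Me2CuLi, TMSCl, THF, −78 °C; MeLi, 0 °C; PhNTf2, 0 °C → rt
Reagents that add atoms: lithium dimethylcuprate, [Li+].C[Cu-]C; N-phenylbis(trifluoromethanesulfonimide), O=S(=O)(N(c1ccccc1)S(=O)(=O)C(F)(F)F)C(F)(F)F
Why: Cuprate conjugate addition to the β,β-disubstituted enone occurs anti to the adjacent pseudoaxial C8 methyl (A1,2 strain), setting quaternary C9 with 9-CH3 trans to 8-CH3 and CH2Ar cis to it; MeLi regenerates the regiodefined enolate, which is O-triflated (McMurry–Scott).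

**Step 8**
Reactants: 9; 10, 1-chloro-3-iodopropane (as its zinc reagent)
Product: 11, 4-chloro-1-{(3R,4R)-3,4-dimethyl-3-[(2,3,5,6-tetramethoxyphenyl)methyl]cyclohex-1-en-1-yl}butan-1-one
Conditions: 10, Zn, LiCl, THF, 25 °C; then 9, Pd(PPh3)4 (5 mol %), CO (3 atm), THF/NMP, 50 °C
Reagents that add atoms: 3-chloropropylzinc iodide (from 10), ClCCC[Zn]I; carbon monoxide, [C-]#[O+]
Why: Carbonylative Negishi coupling (oxidative addition at the unhindered vinyl triflate, CO insertion, transmetalation of the chloride-tolerant alkylzinc) gives the acyl cyclohexene; no stereocentre is affected.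

**Step 9**
Reactants: 11
Product: 12, (4aS,5R,6R,8aR)-5,6,8a-trimethyl-5-[(2,3,5,6-tetramethoxyphenyl)methyl]octahydronaphthalen-1(2H)-one (cis-fused)
Conditions: Ni(salen) (10 mol %), Bu4NI (20 mol %), TMSCl (3 equiv), 0.1 M Bu4NBF4/DMF, divided cell, RVC cathode, −1.1 V vs SCE, 40 °C, 2.2 F/mol; strip TMSCl in vacuo; MeI (5 equiv), TBAT (1.5 equiv), −20 °C → rt
Reagents that add atoms: iodomethane, CI
Why: Proposed new method: a one-flask Ni(I)(salen)-mediated cathodic radical–polar crossover annulation with angular methylation, in which Ni(I) (generated well positive of the enone wave) takes iodine from the alkyl iodide formed by catalytic Finkelstein exchange, the primary C1 radical closes 6-endo onto C10 of the tethered enone (5-exo would attack the fully substituted α-carbon and is electronically mismatched) anti to the pseudoaxial C9–CH2Ar and away from the C8 methyl so that 10-H ends on the CH2Ar face, the α-keto radical is reduced and O-silylated to the single Δ4(5) silyl enol ether (TMSCl prevents the basic enolate from deprotonating unreacted 11), and fluoride then releases the ammonium enolate, which MeI attacks cis to 10-H (β-face shielded by axial 9-CH3, plus the usual cis preference of 1-decalone Δ1(9)-enolates) to give the cis-decalin; closest known chemistry is Ni(I)/Co(I)-mediated electroreductive radical cyclisation of haloalkyl enones with protonation, SmI2 or Li/NH3 reductive cyclisation–alkylation, and Kuwajima fluoride-mediated alkylation of silyl enol ethers.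

**Step 10**
Reactants: 12
Product: 13, 3-{[(1R,2R,4aR,8aS)-1,2,4a-trimethyl-5-methylidenedecahydronaphthalen-1-yl]methyl}-1,2,4,5-tetramethoxybenzene
Conditions: Ph3PCH3Br, KOt-Bu, toluene, 90 °C
Reagents that add atoms: methylenetriphenylphosphorane, C=P(c1ccccc1)(c1ccccc1)c1ccccc1
Why: Wittig methylenation under forcing conditions converts the hindered α-quaternary ketone to the exocyclic alkene; no epimerisable stereocentre is present (C5 is quaternary, C10 is β to the carbonyl).

**Step 11**
Reactants: 13
Product: 14, 2,5-dimethoxy-3-{[(1R,2R,4aR,8aS)-1,2,4a-trimethyl-5-methylidenedecahydronaphthalen-1-yl]methyl}cyclohexa-2,5-diene-1,4-dione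
Conditions: CAN, MeCN/H2O, 0 °C
Reagents that add atoms: water, O
Why: CAN oxidative demethylation of the tetramethoxyarene gives the 2,5-dimethoxy-p-quinone and leaves the exocyclic alkene alone; any 4,5-dimethoxy-o-quinone by-product converges in step 12.

**Step 12**
Reactants: 14
Product: 15, the target
Conditions: KOH, MeOH/H2O, 0 °C → rt; then aq. NaH2PO4
Reagents that add atoms: potassium hydroxide, [K+].[OH-]
Why: Vinylogous-ester saponification (addition–elimination) occurs at the methoxy group flanked by the alkyl chain, which is twisted out of conjugation and more electrophilic, and the resulting vinylogous carboxylate resists a second hydrolysis; the mild acidic work-up avoids isomerising the exocyclic alkene.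

## Compound list

1 | (R)-(+)-pulegone | C[C@@H]1CCC(=C(C)C)C(=O)C1 | starting material
2 | (R)-3-methyl-6-(propan-2-ylidene)cyclohex-1-en-1-yl triflate | C[C@@H]1CCC(=C(C)C)C(OS(=O)(=O)C(F)(F)F)=C1 | intermediate
3 | (R)-3-methyl-6-oxocyclohex-1-en-1-yl triflate | C[C@@H]1CCC(=O)C(OS(=O)(=O)C(F)(F)F)=C1 | intermediate
4 | (R)-4-methylcyclohex-2-en-1-one | C[C@@H]1CCC(=O)C=C1 | intermediate
5 | 1,2,4,5-tetramethoxybenzene | COc1cc(OC)c(OC)cc1OC | starting material
6 | (2,3,5,6-tetramethoxyphenyl)methanol | COc1cc(OC)c(OC)c(CO)c1OC | intermediate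
7 | 3-(chloromethyl)-1,2,4,5-tetramethoxybenzene | COc1cc(OC)c(OC)c(CCl)c1OC | intermediate
8 | (R)-4-methyl-3-[(2,3,5,6-tetramethoxyphenyl)methyl]cyclohex-2-en-1-one | C[C@@H]1CCC(=O)C=C1Cc1c(OC)c(OC)cc(OC)c1OC | intermediate
9 | (3R,4R)-3,4-dimethyl-3-[(2,3,5,6-tetramethoxyphenyl)methyl]cyclohex-1-en-1-yl triflate | C[C@@H]1CCC(OS(=O)(=O)C(F)(F)F)=C[C@]1(C)Cc1c(OC)c(OC)cc(OC)c1OC | intermediate
10 | 1-chloro-3-iodopropane | ClCCCI | starting material
11 | 4-chloro-1-{(3R,4R)-3,4-dimethyl-3-[(2,3,5,6-tetramethoxyphenyl)methyl]cyclohex-1-en-1-yl}butan-1-one | C[C@@H]1CCC(C(=O)CCCCl)=C[C@]1(C)Cc1c(OC)c(OC)cc(OC)c1OC | intermediate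
12 | (4aS,5R,6R,8aR)-5,6,8a-trimethyl-5-[(2,3,5,6-tetramethoxyphenyl)methyl]octahydronaphthalen-1(2H)-one | O=C1CCC[C@H]2[C@](C)(Cc3c(OC)c(OC)cc(OC)c3OC)[C@H](C)CC[C@@]12C | intermediate
13 | 3-{[(1R,2R,4aR,8aS)-1,2,4a-trimethyl-5-methylidenedecahydronaphthalen-1-yl]methyl}-1,2,4,5-tetramethoxybenzene | C=C1CCC[C@H]2[C@](C)(Cc3c(OC)c(OC)cc(OC)c3OC)[C@H](C)CC[C@@]12C | intermediate
14 | 2,5-dimethoxy-3-{[(1R,2R,4aR,8aS)-1,2,4a-trimethyl-5-methylidenedecahydronaphthalen-1-yl]methyl}cyclohexa-2,5-diene-1,4-dione | C=C1CCC[C@H]2[C@](C)(CC3=C(OC)C(=O)C=C(OC)C3=O)[C@H](C)CC[C@@]12C | intermediate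
15 | 2-hydroxy-5-methoxy-3-{[(1R,2R,4aR,8aS)-1,2,4a-trimethyl-5-methylidenedecahydronaphthalen-1-yl]methyl}cyclohexa-2,5-diene-1,4-dione (CID71726091) | C=C1CCC[C@H]2[C@](C)(CC3=C(O)C(=O)C=C(OC)C3=O)[C@H](C)CC[C@@]12C | target

## Step count and risks

Total steps: 12. Longest linear sequence: 10 (steps 1–3 and 6–12; steps 4–5 are the arene branch).

Steps most likely to fail:

1. **Step 9 (proposed new step).** Risks: the C1 radical is reduced or captured by Ni before the slow 6-endo closure next to quaternary C9; the γ-chloro ketone cyclises to a cyclopropyl ketone; methylation gives some trans-fused product. Fallback (known chemistry, different ring-A construction): Stille coupling of 9 with tributyl(1-ethoxyvinyl)stannane and acid hydrolysis to the methyl ketone; vinylcuprate addition at C10 with MeI trapping at C5; 9-BBN/H2O2, then I2/PPh3; LDA intramolecular alkylation of the methyl ketone to give 12.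
2. **Step 8.** Risks: the γ-chloroalkylzinc can cyclise to cyclopropane, and direct (non-carbonylative) coupling competes. Fallback: make the methyl ketone from 9 as above, then alkylate its kinetic enolate (LDA) with 2-chloroethyl triflate to reach 11.
3. **Step 6.** Risks: Wurtz coupling of the electron-rich benzylic Grignard, 1,2-addition, or incomplete one-pot dehydrogenation. Fallback: install the benzyl group by enolate alkylation instead, i.e. α′-benzylation of pulegone 1 with LDA and 7 (NaI), then enol triflation, cleavage of the isopropylidene with OsO4/NaIO4 (ozone would attack the arene) and Pd/formate reduction to 8.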